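I looked for what stays put. The flask below sits between two earlier runs that differ in leaving ligand, and the question is how much complex with one exchanged incoming ligand can leave at the asked time.

| flask | starting complex | incoming ligand | leaving ligand | capture agent | remark | time |
|---|---|---|---|---|---|---|
| ochre | 0.30 M | 2 equiv | 3.4 equiv | 0.030 M | run made earlier |  |
| grey | 0.30 M | 2 equiv | 7.5 equiv | 0.030 M | run made earlier |  |
| flask | 0.30 M | 2.00 equiv | 5.00 equiv | 0.0300 M |  | 12 h |

- ochre (time / h: complex with one exchanged / %, complex with two exchanged / %): 1.50: 22, 11; 3.00: 24, 21; 5.00: 20, 30; 6.00: 21, 35; 8.00: 20, 39; 10.0: 19, 41; 12.0: 18, 39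
- grey (time / h: complex with one exchanged / %, complex with two exchanged / %): 1.50: 21, 10; 3.00: 24, 21; 5.00: 22, 27; 6.00: 25, 28; 8.00: 17, 28; 10.0: 18, 29; 12.0: 20, 28

(scatter of a reading: 1.5 percentage points)

- equivalents of incoming ligand to starting complex, everything else as given, that leave most complex with one exchanged at 12 h
- the amount of complex with one exchanged then, in percent of the starting complex charged
- the amount of complex with one exchanged with the amounts as given

- the analysis behind the earlier runs scatters by 1.5 percentage points, standard deviation

Let s, y and z be the starting complex and the complexes with one and two exchanged, as shares of the charge. If the late readings stand near equilibrium, y/s and z/y each scale with the ratio of incoming to leaving ligand, so that ratio cancels in the comproportionation quotient Q = y·y/(s·z). At fixed Q, with s, y and z making up the charge between them, y peaks where s equals z, which gives a ceiling c = √Q/(2 + √Q).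

I averaged the ochre readings from 8.00 h on, which gave y = 19.0% and z = 39.7%, and I took s from what remained unread, which gave my lower end:

s = 41.3%, so Q = 0.220 and c = 19.0%

Grey gave Q = 0.222. The ochre remainder may, however, hide complex held by the capture agent, up to 10.0% of the charge if each takes one complex, and removing this share from s, while still reckoning c on the full charge, gave my upper end:

Q = 0.290, so c = 21.2%

The forecast gave 19.2% at 2.35 equiv and 19% as charged, adding “The optimum is very flat”, and its peak lay inside my bracket.

The flask gives 20.1% at 1.58 equiv and 19.5% as charged, and that peak also lies inside.

    starting complex + incoming ligand ⇌ leaving ligand + complex with one exchanged (K = 6.00, k = 1.43 × 10⁻⁴ /M/s)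
    complex with one exchanged + incoming ligand ⇌ leaving ligand + complex with two exchanged (K = 14.7, k = 2.88 × 10⁻⁴ /M/s)
    complex with one exchanged + capture agent → trapped intermediate (k = 6.43 × 10⁻⁴ /M/s)
    leaving ligand + complex with two exchanged → side product (k = 4.21 × 10⁻⁶ /M/s)

In the flask at 12.0 h, Q is 0.375, above my upper end, with 8.08% trapped intermediate and 8.57% side product together exceeding the share I had set aside. In the neighbouring flask, with 3.40 equiv of incoming ligand, starting complex stood at 10.2% and complex with two exchanged at 53.0%, so Q comes to 0.358, and complex with one exchanged stood at 13.9%.

(The earlier runs and the new flask were computed on assumed constants.)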